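## Retrosynthetic overview

1. The target is a para-depside; the key disconnection is the aryl ester C(=O)–O bond between ring A (the 2,4-dihydroxy-6-methylbenzoyl unit) and the 4-OH of ring B (2-heptyl-4,6-dihydroxybenzoic acid).
2. Ring A donor: 2,4-bis(benzyloxy)-6-methylbenzoic acid, made from commercial 2,4-dihydroxy-6-methylbenzaldehyde by benzylation and Pinnick oxidation.
3. Ring B acceptor: benzyl 2-heptyl-4,6-dihydroxybenzoate, made from commercial 5-heptylresorcinol by C-carboxylation (Ar–CO2H disconnection) and benzyl esterification.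
4. The fragments are joined by mixed-anhydride esterification at the free 4-OH (the 2-OH is hydrogen-bonded to the ester), followed by one hydrogenolysis that removes all three benzyl groups.
5. No ring is formed: both benzene rings are bought intact (ring A is elaborated in steps 1–2, ring B in steps 3–4).

Assumption: the SMILES contains no stereocentre and no stereogenic double bond, so the target is achiral and no stereocontrol is needed.

## Route

Step 1
Reactants: 1 2,4-dihydroxy-6-methylbenzaldehyde
Product: 2 2,4-bis(benzyloxy)-6-methylbenzaldehyde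
Conditions: BnBr (2.4 equiv), K2CO3 (3 equiv), DMF, 60 °C, 6 h
Reagents that add atoms: benzyl bromide, BrCc1ccccc1
Why: Williamson ether synthesis alkylates both phenoxides (the chelated 2-OH needs the warming), and the aldehyde is inert to K2CO3 and BnBr.

Step 2
Reactants: 2 2,4-bis(benzyloxy)-6-methylbenzaldehyde
Product: 3 2,4-bis(benzyloxy)-6-methylbenzoic acid
Conditions: NaClO2 (3 equiv), NaH2PO4 (3 equiv), 2-methyl-2-butene (10 equiv), t-BuOH/THF/H2O, 0 °C to rt
Reagents that add atoms: sodium chlorite (NaClO2), [Na+].[O-]Cl=O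
Why: Pinnick oxidation converts the hindered, electron-rich aldehyde to the acid without touching the benzyl ethers, and the alkene traps hypochlorous acid so the ring is not chlorinated.

Step 3
Reactants: 4 5-heptylbenzene-1,3-diol (5-heptylresorcinol)
Product: 6 2-heptyl-4,6-dihydroxybenzoic acid, via magnesium 2-carboxylato-3-heptyl-5-hydroxyphenolate 5 (not isolated)
Conditions: MeOMgOCO2Me (2 M in DMF, 4 equiv), 120 °C, 3 h, N2 sweep; then ice-cold 2 M HCl
Reagents that add atoms: methoxymagnesium methyl carbonate (MeOMgOCO2Me), COC(=O)O[Mg]OC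
Why: Kolbe–Schmitt-type ortho-carboxylation with the Stiles reagent delivers CO2 to the carbon ortho to one OH and para to the other, driven by chelation of divalent magnesium between phenoxide and the new carboxylate; cold acidic work-up avoids decarboxylation.

Step 4
Reactants: 6 2-heptyl-4,6-dihydroxybenzoic acid
Product: 7 benzyl 2-heptyl-4,6-dihydroxybenzoate
Conditions: BnBr (1.05 equiv), KHCO3 (1.1 equiv), DMF, rt, 16 h
Reagents that add atoms: benzyl bromide, BrCc1ccccc1
Why: Chemoselective SN2 O-alkylation of the carboxylate, because hydrogencarbonate deprotonates only the carboxylic acid (pKa about 3) and not the phenols, so no benzyl ether forms.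

Step 5
Reactants: 3 2,4-bis(benzyloxy)-6-methylbenzoic acid; 7 benzyl 2-heptyl-4,6-dihydroxybenzoate
Product: 9 benzyl 4-{[2,4-bis(benzyloxy)-6-methylbenzoyl]oxy}-2-heptyl-6-hydroxybenzoate, via mixed trifluoroacetic anhydride 8 (not isolated)
Conditions: (CF3CO)2O (3 equiv), dry toluene, rt, 3 h; aqueous NaHCO3 work-up
Reagents that add atoms: none
Why: Mixed-anhydride esterification with trifluoroacetic anhydride transfers the hindered aroyl group to the free 4-OH only, since the 2-OH is hydrogen-bonded to the ester carbonyl and flanked by it; benzyl groups survive and any aryl trifluoroacetate is cleaved in the work-up.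

Step 6
Reactants: 9 benzyl 4-{[2,4-bis(benzyloxy)-6-methylbenzoyl]oxy}-2-heptyl-6-hydroxybenzoate
Product: 10 4-[(2,4-dihydroxy-6-methylbenzoyl)oxy]-2-heptyl-6-hydroxybenzoic acid
Conditions: H2 (1 atm), 10% Pd/C, EtOAc, rt, 2 h
Reagents that add atoms: none
Why: Catalytic hydrogenolysis cleaves the two benzyl ethers and the benzyl ester at their benzylic C–O bonds, leaves the aryl ester (depside) link and both arenes intact, and the non-nucleophilic solvent prevents transesterification.

## Compound list

1 | 2,4-dihydroxy-6-methylbenzaldehyde | Cc1cc(O)cc(O)c1C=O | starting material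
2 | 2,4-bis(benzyloxy)-6-methylbenzaldehyde | Cc1cc(OCc2ccccc2)cc(OCc2ccccc2)c1C=O | intermediate
3 | 2,4-bis(benzyloxy)-6-methylbenzoic acid | Cc1cc(OCc2ccccc2)cc(OCc2ccccc2)c1C(=O)O | intermediate
4 | 5-heptylbenzene-1,3-diol (5-heptylresorcinol) | CCCCCCCc1cc(O)cc(O)c1 | starting material
5 | magnesium 2-carboxylato-3-heptyl-5-hydroxyphenolate (chelate formed in the flask, not isolated) | CCCCCCCc1cc(O)cc2O[Mg]OC(=O)c12 | intermediate
6 | 2-heptyl-4,6-dihydroxybenzoic acid | CCCCCCCc1cc(O)cc(O)c1C(=O)O | intermediate
7 | benzyl 2-heptyl-4,6-dihydroxybenzoate | CCCCCCCc1cc(O)cc(O)c1C(=O)OCc1ccccc1 | intermediate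
8 | 2,4-bis(benzyloxy)-6-methylbenzoic trifluoroacetic anhydride (mixed anhydride formed in the flask, not isolated) | Cc1cc(OCc2ccccc2)cc(OCc2ccccc2)c1C(=O)OC(=O)C(F)(F)F | intermediate
9 | benzyl 4-{[2,4-bis(benzyloxy)-6-methylbenzoyl]oxy}-2-heptyl-6-hydroxybenzoate | CCCCCCCc1cc(OC(=O)c2c(C)cc(OCc3ccccc3)cc2OCc2ccccc2)cc(O)c1C(=O)OCc1ccccc1 | intermediate
10 | 4-[(2,4-dihydroxy-6-methylbenzoyl)oxy]-2-heptyl-6-hydroxybenzoic acid | CCCCCCCc1cc(OC(=O)c2c(C)cc(O)cc2O)cc(O)c1C(=O)O | target

## Step count and risks

Total step count: 6. Longest linear sequence: 4 steps (1 → 2 → 3 → 9 → 10, or equally 4 → 6 → 7 → 9 → 10).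

Steps most likely to fail, most risky first:

**Step 3 (carboxylation).** It may stall, give some of the 2,6-dihydroxy regioisomer, or lose CO2 again on work-up. The fallback sets out from 4 and comes back to the route at 10, carrying the carboxyl carbon as an aldehyde until after the coupling. Vilsmeier–Haack formylation of 4 (POCl3, DMF, 0 °C to rt) gives [(2-heptyl-4,6-dihydroxyphenyl)methylidene]dimethylammonium chloride F1, which is hydrolysed in the aqueous work-up (water, 50 °C) to 2-heptyl-4,6-dihydroxybenzaldehyde F2. F2 is acylated at its free 4-OH by acid 3 through mixed anhydride 8 ((CF3CO)2O, toluene, rt) to give 4-formyl-3-heptyl-5-hydroxyphenyl 2,4-bis(benzyloxy)-6-methylbenzoate F3. Pinnick oxidation of F3 (NaClO2, NaH2PO4, 2-methyl-2-butene, t-BuOH/THF/H2O) gives 4-{[2,4-bis(benzyloxy)-6-methylbenzoyl]oxy}-2-heptyl-6-hydroxybenzoic acid F4. Hydrogenolysis of F4 (H2, 10% Pd/C, EtOAc) gives 10. The total stays at six steps, and compounds 5, 6, 7 and 9 are bypassed.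

**Step 5 (depside coupling).** The acid is hindered on both ortho positions, and transient trifluoroacetates or acylation at the wrong hydroxyl could lower the yield. The fallback sets out from 3 and comes back at 9, replacing in-flask activation by a preformed, more reactive acyl donor. Acid 3 is treated with (COCl)2 and catalytic DMF in CH2Cl2 (0 °C to rt) and evaporated to give 2,4-bis(benzyloxy)-6-methylbenzoyl chloride F5. F5 is added to 7 in pyridine with catalytic DMAP (0 °C to rt) and acylates the more acidic, non-chelated 4-OH to give 9.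

**Step 4 (benzyl ester formation).** Partial O-benzylation of the 4-OH or decarboxylation of 6 in basic DMF could occur. The fallback sets out from 6 and comes back at 7, delivering the benzyl group as a nucleophile instead of an electrophile so that no phenol ether can form. Acid 6 is condensed with acetone in (CF3CO)2O/CF3CO2H (0 °C to rt) to give 5-heptyl-7-hydroxy-2,2-dimethyl-4H-1,3-benzodioxin-4-one F6. F6 is opened by benzyl alcohol (5 equiv) with Cs2CO3 (2.2 equiv) in THF at 50 °C, a transesterification that releases acetone and gives 7.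

## Further compounds

F1 | step 3 | [(2-heptyl-4,6-dihydroxyphenyl)methylidene]dimethylammonium chloride | CCCCCCCc1cc(O)cc(O)c1C=[N+](C)C.[Cl-]
F2 | step 3 | 2-heptyl-4,6-dihydroxybenzaldehyde | CCCCCCCc1cc(O)cc(O)c1C=O
F3 | step 3 | 4-formyl-3-heptyl-5-hydroxyphenyl 2,4-bis(benzyloxy)-6-methylbenzoate | CCCCCCCc1cc(OC(=O)c2c(C)cc(OCc3ccccc3)cc2OCc2ccccc2)cc(O)c1C=O
F4 | step 3 | 4-{[2,4-bis(benzyloxy)-6-methylbenzoyl]oxy}-2-heptyl-6-hydroxybenzoic acid | CCCCCCCc1cc(OC(=O)c2c(C)cc(OCc3ccccc3)cc2OCc2ccccc2)cc(O)c1C(=O)O
F5 | step 5 | 2,4-bis(benzyloxy)-6-methylbenzoyl chloride | Cc1cc(OCc2ccccc2)cc(OCc2ccccc2)c1C(=O)Cl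
F6 | step 4 | 5-heptyl-7-hydroxy-2,2-dimethyl-4H-1,3-benzodioxin-4-one | CCCCCCCc1cc(O)cc2OC(C)(C)OC(=O)c12
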